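The numbers in the tables were generated by integration with made-up constants; noise was put on by code.

Time is what I reckon in: each of the four flasks has 3.00 min left after its addition ends, and I ask how far the charge can get towards over-reaction product in that time at 25 °C.

| setting | north | west | maple | oak | elm | larch |
|---|---|---|---|---|---|---|
| starting material | 10 mM | 5 mM | 10 mM | 10 mM | 10 mM | 10 mM (fed, over 2.0 min) |
| partner | 13 mM | 13 mM | 13.0 mM (in portions, 5, over 2.0 min) | 13.0 mM (fed, over 2.0 min) | 13.0 mM (fed, over 2.0 min) | 13.0 mM |
| temperature | 25 °C | 25 °C | 25 °C | 25 °C |  | 25 °C |
| remark | run made earlier | run made earlier | first portion at the start, last at 2.0 min | all else is in the flask from the start; the feed brings no volume worth counting | the addition at −15 °C, then warmed to 25 °C; the feed brings no volume worth counting | all else is in the flask from the start; the feed brings no volume worth counting |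
| time |  |  | 5.0 min | 5.0 min | 5.0 min | 5.0 min |

north run (percent of the starting material charged)

| time / min | over-reaction product / % | target / % |
|---|---|---|
| 0.250 | 44 | 12 |
| 0.500 | 62 | 4 |
| 1.33 | 81 | 4 |
| 3.00 | 94 | 0 |

west run (percent of the starting material charged)

| time / s | over-reaction product / % | target / % |
|---|---|---|
| 15.0 | 42 | 8 |
| 30.0 | 58 | 4 |
| 50.0 | 64 | 2 |
| 60.0 | 70 | 2 |

(readings scatter by 2 percentage points)

* the flask that comes out highest in amount of over-reaction product, in percent of the starting material charged; "all alike" if 1.5 percentage points covers them all (maple / oak / elm / larch / all alike)
* amount of over-reaction product at the end, in percent of the starting material charged, maple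
* amount of over-reaction product at the end, in percent of the starting material charged, oak
* amount of over-reaction product at the end, in percent of the starting material charged, elm
* amount of over-reaction product at the end, in percent of the starting material charged, larch

- a species is counted by the starting material in it: one side product counts as two
- the numbers in the tables scatter by 2 percentage points (one standard deviation)
- steps thought possible: starting material + partner <-> intermediate A; starting material -> intermediate B; partner + intermediate B -> target; target -> over-reaction product; starting material + target -> side product
- the earlier runs do not show what temperature does; that part of a forecast is a guess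

I call the gap 100% less over-reaction product, and I work in powers of ten. In north, target and over-reaction product together reach 56.0% by 0.250 min, a burst slope of 1.43 /min. Later the gap falls from 19.0% at 1.33 min to 6.00% at 3.00 min, which gives 0.300 /min. This is the tail slope, the powers of ten by which the gap shrinks per minute after the burst. It is a rough reading: the last gap carries a scatter of 2 percentage points.

Two extreme flasks can be solved in the head. In the first, the whole gap stands open when the addition ends, and the tail closes 0.899 powers of ten, so the flask ends at 87.4%. In the second, the gap is closed when the addition ends, so the flask ends at 100% less its side product. I expect a real flask to lie between them, because its gap at the end of the addition lies between whole and closed, and I take the tail as the slower slope. I place elm near the first, though what cold does is a guess, and the flasks held at 25 °C near the second.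

The forecast names oak as highest, with maple 97%, oak 98%, elm 93% and larch 96%, saying “Feeding partner (oak) lets starting material pass to B before much A or target forms, so it ends cleanest”. Its elm stands above my lower extreme.

The flasks give maple 97.5%, oak 99.4%, elm 92.8% and larch 97.4%, so oak is highest, as the forecast named it.

    starting material + partner ⇌ intermediate A (K = 1400 /M, k = 38.0 /M/s, Ea = 42.0 kJ/mol, ΔH = −46.0 kJ/mol)
    starting material → intermediate B (k = 0.330 /s, Ea = 84.0 kJ/mol)
    partner + intermediate B → target (k = 82.0 /M/s, Ea = 51.0 kJ/mol)
    target → over-reaction product (k = 0.180 /s, Ea = 73.0 kJ/mol)
    starting material + target → side product (k = 10.0 /M/s, Ea = 47.0 kJ/mol)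
    (constants at 25 °C)

Elm's gap falls from 99.4% at 2.00 min to 7.22% at 5.00 min, a slope of 0.380 /min against the tail's 0.300 /min, and larch's gap of 30.6% at 2.00 min, taken down the tail, gives 96.1% beside its 97.4%. The tail's half-life of 1.00 min is longer than target's 0.064 min on its way to over-reaction product in elm at 5.00 min, and there elm holds target at 0.305% beside intermediate A, its resting state, at 2.21%.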